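Do not stretch the earliest split backwards in time: a first reading carries the scatter of two numbers, and it speaks of its own moment, not an earlier one.

| setting | summer | dawn | flask |
|---|---|---|---|
| substrate | 0.074 M | 0.17 M | 0.11 M |
| partner | 0.116 M | 0.116 M | 0.116 M |
| remark | run made earlier | run made earlier |  |
| time |  |  | 1.5 h |

| run | time / min | target / % | side product / % |
|---|---|---|---|
| summer | 3.00 | 52 | 16 |
| summer | 8.00 | 79 | 16 |
| summer | 15.0 | 84 | 16 |
| summer | 25.0 | 83 | 19 |
| summer | 30.0 | 80 | 15 |
| summer | 40.0 | 81 | 15 |
| summer | 50.0 | 81 | 17 |
| dawn | 8.00 | 79 | 17 |
| dawn | 15.0 | 81 | 18 |
| dawn | 25.0 | 87 | 18 |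
| dawn | 30.0 | 80 | 18 |
| dawn | 40.0 | 79 | 15 |
| dawn | 50.0 | 85 | 20 |

(readings scatter by 2 percentage points)

1. share of target in target plus side product at 30 s
2. share of target in target plus side product at 6.0 min
3. share of target in target plus side product at 1.5 h
4. which of target and side product there is more of at 1.5 h

- what is said of target includes crystals
- crystals is a solid; its amount is given per volume of the solution
- the numbers in the tables scatter with a standard deviation of 2 percentage points
- on the list of suspects stand: substrate -> intermediate A; intermediate A <-> intermediate B; intermediate A -> target; intermediate B -> side product; crystals <-> target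

Sum the readings from 8.00 min on, the first time both runs share, when the amounts may still be climbing but the split already reads 83.2% in summer and 82.3% at dawn, and take target over target plus side product, with crystals counted inside target:

summer 83.3%, dawn 82.2%

both together 82.8%

Carry this as the end share, the selectivity of the finished run, and since c(substrate) from 0.074 M to 0.17 M moves it by 1 percentage point, give it to the flask at 0.11 M for 6.0 min and 1.5 h, with target ahead.

Bracket the share at 30 s: on the suspect list side product lies one step further on than target, through intermediate B, so the share starts at 100 and falls towards 82.8%, which makes 100 the ceiling and 82.8% the floor. Then go round once more and put 82.8% back into the first summer reading: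

side product expected beside 52% of target: 10.8%; read: 16%

That reading stands 5.2 points above the expectation, against a scatter of 2 points, and it speaks of 3.00 min, not of 30 s, so it leaves the bracket as it stands; name the floor, 82.8%, as the working value for 30 s, a choice and not a reading.

The forecast says 76%, 82%, 83% and target, adding “At 30 s nothing has been measured and the mechanism is ambiguous, so the range is wide.” Its 30 s value stands outside the bracket, under the floor.

The flask gives 83.2%, 82.5% and 82.5%, with target ahead at 82.5%, so the 30 s share lies inside the bracket, 0.4 points over the floor.

    substrate → intermediate A (k = 0.00750 s⁻¹)
    intermediate A ⇌ intermediate B (K = 0.460, k = 0.520 s⁻¹)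
    intermediate A → target (k = 0.0320 s⁻¹)
    intermediate B → side product (k = 0.0150 s⁻¹)
    crystals ⇌ target, rate k5*(cs5 - [target]) while solid is left; crystals form when [target] > cs5 (solubility = 0.0660 M, k = 0.210 s⁻¹)

In the flask, the forward step from intermediate A to intermediate B has a half-life of 0.022 min, taken at 0.0257 h, far shorter than 30 s. At that same moment intermediate B falls back 75 times faster than it goes on, a pre-equilibrium between the two intermediates. The neighbour flask with 0.070 M of partner ends at 82.5%, beside the carried 82.8%, with 100% of its partner still unbound.

The data stem from a simulated flask on assumed constants; the scatter is artificial.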